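## The problem

Target 17 is a (2S)-flavan: ring A is fused to the pyran ring, and C2 carries a pentasubstituted catechol, ring B. C2 is the only stereocentre, so no other centre can control it; a catalyst has to set it and the rest of the route has to leave it alone. C2 is a benzylic ether carbon. Once ring B has a free 4'-hydroxyl, the O1–C2 bond can open reversibly to a para-quinone methide under base, acid or strong heating, and that would racemise the compound. The arenes carry three C-allyl groups of two kinds: a 1,1-dimethylallyl group at C6 next to the 7-hydroxyl, and prenyl groups at C2' and C5' on either side of the 3',4'-diol. Each sits ortho to a phenolic oxygen, which is the pattern left by an aromatic Claisen rearrangement (a prenyl ether gives a 1,1-dimethylallyl group, a 1,1-dimethylallyl ether gives a prenyl group). The catechol is easily oxidised, and the prenyl and vinyl groups tolerate neither catalytic hydrogenation nor protic acid next to free phenols, so they should arrive last and under neutral conditions. The ring-forming step rests on one feature: C4a of ring A is ortho to O1 and para to the C7 oxygen. A propargyl unit attached to O1 therefore has its terminal carbon next to the most nucleophilic free carbon of ring A, and C4–C4a can be closed by hydroarylation of the alkyne.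

## Retrosynthesis

**Three aryl–carbon bonds.** C6–C(quaternary), C2'–CH2 and C5'–CH2 of 17 are cut together by a retro-Claisen step. This leads, through the triacetate 16, to the tris-ether 15, which has a prenyl ether on O7 and two 1,1-dimethylallyl ethers on O3' and O4'. Cutting all three at once is preferred to separate C-allylations because the ortho relationship to oxygen then fixes every position, and no alkene has to survive earlier steps. The forward reaction must send the ring A group to C6 and not to C8. The phenols are capped as acetates as they form, so that no free 4'-hydroxyl is exposed to the high temperature that ring A requires.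

**Two tertiary ether bonds.** The two tertiary O–C bonds of 15 are cut. Tertiary allyl ethers cannot be made by direct displacement, so 15 is traced to the bis(propargyl) ether 14 by semi-hydrogenation, and 14 to the catechol 12 and the tertiary propargylic chloride 13. The forward etherification must place two bulky ethers on neighbouring oxygens without disturbing the prenyl ether.

**Differentiating O7 from the catechol.** The catechol 12 is traced to the bis-pivalate 11, and 11 to the 7-hydroxyflavan 9 and prenyl bromide 10. Ring A needs a primary allyl ether and ring B needs tertiary ones, so the two sets of oxygens must be addressed in turn. The pivalates that are useful earlier in the route provide this differentiation at no extra cost.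

**Saturation and debenzylation.** Flavan 9 comes from the 2H-chromene 8 by adding hydrogen across C3=C4 and cleaving the benzyl ether on O7. Both happen in one hydrogenation, which is why benzyl is chosen for O7. No C-allyl group is present yet.

**C4–C4a, the ring-closing bond.** Chromene 8 is opened at C4–C4a to the aryl propargyl ether 7. This cut is preferred to O1–C8a or C3=C4 because it turns the ring closure into an isomerisation with no by-product and no pre-functionalised ring A, and because it leaves the bonds at C2 untouched. The precursor 7 is acyclic apart from its two benzene rings. The forward reaction must choose the carbon para to the benzyloxy group and must not ionise the O1–C2 bond. The two pivalates make ring B electron-poor for that purpose.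

**O1–C2, the stereocentre.** Ether 7 is cut at O1–C2 into the racemic propargylic acetate 5 and 3-(benzyloxy)phenol 6. A copper-catalysed substitution through an allenylidene converts both enantiomers of 5 into one enantiomer of 7, so no resolved alcohol is needed.

**The propargylic carbon.** Acetate 5 is cut at the carbinol–alkyne bond to the aldehyde 2 and ethynylmagnesium bromide 3; the alkoxide 4 is acetylated in the same flask. Aldehyde 2 is the bis-pivalate of 3,4-dihydroxybenzaldehyde 1.

## Roads not taken

**Alternative 1:** The cut is O1–C8a. The open-chain bromo carbinol A1 would be closed by a copper–phenanthroline catalyst and carbonate base, the secondary alkoxide displacing the bromide on ring A, to give the tris(methoxymethyl) ether A2 of the target.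
- Merits: the bromide marks C8a, so the closure has no regiochemical question. The stereocentre would come from a catalytic ketone reduction of high reliability, and the C2–O bond is never broken. The route is convergent. In these three respects it is better than the chosen plan.
- Weak points: A1 already carries all three C-allyl groups, so the Claisen chemistry has to be run on two separate fragments. The enone that joins them must be reduced at its conjugated alkene in the presence of three other alkenes. The last step removes three methoxymethyl groups from A2 with acid, which are the conditions under which prenyl groups ortho to phenols cyclise and a flavan with an electron-rich ring B ionises at C2.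
- Comparison: the chosen plan gives up the regiochemical certainty and the convergence. In return, nothing harsher than heat and ammonia is used once the allyl groups exist, and one thermal operation installs all three on a finished flavan.

**Alternative 2:** C4–C4a and O1–C2 are cut together, back to caffeyl alcohol A3 and 3-(prenyloxy)phenol A4. A chiral BINOL-derived phosphoric acid would ionise A3 to a vinylogous para-quinone methide, which would alkylate A4 ortho to its hydroxyl to give the cinnamylphenol A5. A5 would then close through a second para-quinone methide to the flavan A6.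
- Merits: A6 is the same substance as 12, which the chosen route reaches only after seven steps. In step economy this road is far better, and it needs no protecting groups.
- Weak points: the enantio-determining oxa-cyclisation has no close precedent on such a substrate. A4 has three nucleophilic ring carbons and an oxygen, and the allyl cation can be attacked at either end. A3 is an electron-rich catechol that oligomerises under acid, and the prenyl ether of A4 is acid-labile. Most seriously, the O1–C2 bond of A6 stays ionisable under the acid that forms it as long as the 4'-hydroxyl is free, so the enantiomeric purity would depend on a reversible step.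
- Comparison: the chosen plan is seven steps longer to this point. Against that, every step has close precedent, and the stereocentre is formed irreversibly and then shielded by the ring B esters. If A6 could be obtained this way in high enantiomeric purity, it would replace steps 1 to 7.

**Alternative 3:** The cut is C3=C4. The diene A7, an aryl allyl ether with a vinyl group on ring A, would be closed by a second-generation ruthenium metathesis catalyst to the chromene A8.
- Merits: the position of the vinyl group fixes the regiochemistry. This is better than the chosen plan, which relies on an electronic and steric preference. Ring-closing metathesis of such dienes is robust and neutral.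
- Weak points: A7 needs an ortho-vinylphenol and an enantioselective branched allylic etherification of that hindered phenol, which costs several more steps than a Grignard addition and a propargylic substitution. Its methoxymethyl ethers leave ring B electron-rich, so A8 and the flavan derived from it are prone to ionisation at C2, and the acetals must later be removed with acid. Alkene migration in the allyl ether is a known side reaction of the metathesis.
- Comparison: the chosen plan accepts the regiochemical risk. In return it has a shorter approach to the cyclisation substrate, an isomerisation with no by-product, and ester protection that stabilises C2 and is removed without acid.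

Key step: step 4

Assumption: the sense of induction of the copper–pybox catalyst in step 3 has to be confirmed on the first run; (R,R)-Ph-pybox is written, and its mirror image is to be used if it proves to deliver the (R)-ether.

## Route

Step 1
Reactants: 1 3,4-dihydroxybenzaldehyde
Product: 2 3,4-bis(pivaloyloxy)benzaldehyde
Conditions: PivCl (2.4 equiv), Et3N (3 equiv), DMAP (5 mol%), CH2Cl2, 0 °C to rt
Reagents that add atoms: pivaloyl chloride, CC(C)(C)C(Cl)=O
Why: DMAP-catalysed O-acylation of both phenols; the aldehyde is inert, and the hindered esters are chosen to survive the Grignard reagent and to make ring B electron-poor for steps 3 to 5.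

Step 2
Reactants: 2 3,4-bis(pivaloyloxy)benzaldehyde; 3 ethynylmagnesium bromide
Product: 5 racemic 1-[3,4-bis(pivaloyloxy)phenyl]prop-2-yn-1-yl acetate, via bromomagnesium propargylic alkoxide 4 (not isolated)
Conditions: HC≡CMgBr (1.15 equiv), THF, −78 to −30 °C; then Ac2O (2 equiv), −30 °C to rt
Reagents that add atoms: acetic anhydride, CC(=O)OC(C)=O
Why: Grignard 1,2-addition to the aldehyde is much faster than attack on the hindered aryl pivalates at low temperature, and the magnesium alkoxide is O-acetylated in the same flask. A racemate is sufficient because step 3 is enantioconvergent.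

Step 3
Reactants: 5 racemic 1-[3,4-bis(pivaloyloxy)phenyl]prop-2-yn-1-yl acetate; 6 3-(benzyloxy)phenol
Product: 7 (S)-3-(benzyloxy)phenyl 1-[3,4-bis(pivaloyloxy)phenyl]prop-2-yn-1-yl ether
Conditions: Cu(OTf)2 (5 mol%), (R,R)-Ph-pybox (6 mol%), iPr2NEt (1.2 equiv), CH2Cl2, −20 °C
Reagents that add atoms: none
Why: Copper-catalysed enantioselective propargylic etherification: the copper acetylide of 5 (monovalent copper formed in the flask) loses acetate to give a copper allenylidene, and the phenoxide adds to its γ-carbon on the face left open by the pybox ligand. Both enantiomers of 5 pass through the same allenylidene, so the ligand alone sets C2, and the amine base favours attack through oxygen over the ring carbons of 6.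

Step 4
Reactants: 7 (S)-3-(benzyloxy)phenyl 1-[3,4-bis(pivaloyloxy)phenyl]prop-2-yn-1-yl ether
Product: 8 (S)-7-(benzyloxy)-2-[3,4-bis(pivaloyloxy)phenyl]-2H-chromene
Conditions: Ph3PAuNTf2 (3 mol%), CH2Cl2, rt, dark
Reagents that add atoms: none
Why: The cationic monovalent gold of Ph3PAuNTf2 binds the terminal alkyne of 7 as a π-acid, and the ring A carbon ortho to the ether oxygen and para to the benzyloxy group attacks the terminal alkyne carbon anti to gold, forming C4–C4a in a 6-endo-dig Friedel–Crafts closure of the pyran ring. Loss of the ring proton rearomatises the Wheland intermediate to a vinylgold species, and protodeauration leaves the C3=C4 alkene and returns the catalyst. The closest known reaction type is the gold- or platinum-catalysed intramolecular hydroarylation of aryl propargyl ethers to 2H-chromenes. No stereocentre is created: C2 is the propargylic carbon set in step 3, none of its bonds is made or broken, and its configuration should pass unchanged into 8. Endo closure over 5-exo closure is the normal outcome for aryl propargyl ethers, because the ether oxygen disfavours positive charge at the internal alkyne carbon and the five-membered transition state is strained. Attack para and not ortho to the benzyloxy group is favoured by the stronger para activation and by crowding at the carbon between the two oxygens. Ionisation of O1–C2 and a propargyl Claisen shift would both erase the stereocentre; the two electron-withdrawing pivalates on ring B and the room-temperature conditions are there to suppress them.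

Step 5
Reactants: 8 (S)-7-(benzyloxy)-2-[3,4-bis(pivaloyloxy)phenyl]-2H-chromene
Product: 9 (S)-2-[3,4-bis(pivaloyloxy)phenyl]chroman-7-ol
Conditions: H2 (1 atm), Pd/C (10%), EtOAc, rt
Reagents that add atoms: none
Why: Heterogeneous catalytic hydrogenation saturates the styrenic C3=C4 alkene and hydrogenolyses the benzyl ether in one operation. The O1–C2 bond should hold because the ester-bearing ring B makes that benzylic position electron-poor, and C2 itself is not touched.

Step 6
Reactants: 9 (S)-2-[3,4-bis(pivaloyloxy)phenyl]chroman-7-ol; 10 prenyl bromide (1-bromo-3-methylbut-2-ene)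
Product: 11 (S)-7-(3-methylbut-2-enyloxy)-2-[3,4-bis(pivaloyloxy)phenyl]chroman
Conditions: K2CO3 (2 equiv), acetone, 45 °C
Reagents that add atoms: none
Why: Williamson ether synthesis at the only free phenol; the aryl pivalates are stable to anhydrous carbonate, and a ring A phenoxide cannot open the pyran ring.

Step 7
Reactants: 11 (S)-7-(3-methylbut-2-enyloxy)-2-[3,4-bis(pivaloyloxy)phenyl]chroman
Product: 12 (S)-4-[7-(3-methylbut-2-enyloxy)chroman-2-yl]benzene-1,2-diol
Conditions: iBu2AlH (5 equiv), CH2Cl2, −78 °C; aq. KNaC4H4O6 (potassium sodium tartrate), Ar
Reagents that add atoms: none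
Why: Hydride reduction cleaves both aryl pivalates at −78 °C and leaves aluminium phenoxides that are released on neutral work-up. No free 4'-phenoxide is formed, so the O1–C2 bond, the prenyl ether and the catechol are not at risk.

Step 8
Reactants: 12 (S)-4-[7-(3-methylbut-2-enyloxy)chroman-2-yl]benzene-1,2-diol; 13 3-chloro-3-methylbut-1-yne
Product: 14 (S)-2-[3,4-bis(2-methylbut-3-yn-2-yloxy)phenyl]-7-(3-methylbut-2-enyloxy)chroman
Conditions: 13 (3 equiv), DBU (3 equiv), CuCl2·2H2O (1 mol%), MeCN, 0 °C, Ar
Reagents that add atoms: none
Why: Copper-catalysed O-propargylation of phenols with a tertiary propargylic chloride: the copper acetylide of 13 loses chloride to an allenylidene-type electrophile, which the phenoxide captures at the tertiary carbon. Neighbouring bis(tertiary propargyl) ethers of catechol-type phenols are known, and 0 °C keeps the transient 4'-phenoxide from opening the pyran ring.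

Step 9
Reactants: 14 (S)-2-[3,4-bis(2-methylbut-3-yn-2-yloxy)phenyl]-7-(3-methylbut-2-enyloxy)chroman
Product: 15 (S)-2-[3,4-bis(2-methylbut-3-en-2-yloxy)phenyl]-7-(3-methylbut-2-enyloxy)chroman
Conditions: H2 (1 atm), Pd/CaCO3 poisoned with Pb(OAc)2, quinoline, EtOAc, rt, stopped at 2 equiv H2
Reagents that add atoms: none
Why: Lindlar-type semi-hydrogenation stops at the alkene for both terminal alkynes; the trisubstituted prenyl alkene and the benzylic ether are inert to the poisoned catalyst.

Step 10
Reactants: 15 (S)-2-[3,4-bis(2-methylbut-3-en-2-yloxy)phenyl]-7-(3-methylbut-2-enyloxy)chroman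
Product: 16 (S)-7-acetoxy-6-(2-methylbut-3-en-2-yl)-2-[3,4-diacetoxy-2,5-bis(3-methylbut-2-enyl)phenyl]chroman
Conditions: Ac2O (10 equiv), PhNEt2, 130 °C then 195 °C, sealed tube, Ar
Reagents that add atoms: acetic anhydride, CC(=O)OC(C)=O
Why: Triple aromatic Claisen rearrangement with acylative trapping: the two tertiary ethers shift first, at 130 °C, to their only free ortho carbons C2' and C5', and the prenyl ether shifts at 195 °C to C6, the ortho carbon that is less crowded and remote from O1. Each phenol is acetylated as it forms, which blocks the abnormal Claisen pathway and cyclisation onto the new alkenes and keeps a free 4'-hydroxyl from opening the pyran ring at high temperature. The new quaternary carbon is not a stereocentre, and C2 is untouched.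

Step 11
Reactants: 16 (S)-7-acetoxy-6-(2-methylbut-3-en-2-yl)-2-[3,4-diacetoxy-2,5-bis(3-methylbut-2-enyl)phenyl]chroman
Product: 17 4-[(2S)-7-hydroxy-6-(2-methylbut-3-en-2-yl)chroman-2-yl]-3,6-bis(3-methylbut-2-enyl)benzene-1,2-diol (target)
Conditions: NH3 (7 M in MeOH), 0 °C to rt, Ar
Reagents that add atoms: none
Why: Ammonolysis of aryl acetates is fast even for the hindered C7 ester. Ammonia is too weak a base to build up 4'-phenoxide, so neither ring opening at C2 nor catechol oxidation should intervene.

## Compound list

1 | 3,4-dihydroxybenzaldehyde | O=Cc1ccc(O)c(O)c1 | starting material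
2 | 3,4-bis(pivaloyloxy)benzaldehyde | O=Cc1ccc(OC(=O)C(C)(C)C)c(OC(=O)C(C)(C)C)c1 | intermediate
3 | ethynylmagnesium bromide | C#C[Mg]Br | starting material
4 | bromomagnesium alkoxide of racemic 1-[3,4-bis(pivaloyloxy)phenyl]prop-2-yn-1-ol | C#CC(O[Mg]Br)c1ccc(OC(=O)C(C)(C)C)c(OC(=O)C(C)(C)C)c1 | intermediate
5 | racemic 1-[3,4-bis(pivaloyloxy)phenyl]prop-2-yn-1-yl acetate | C#CC(OC(C)=O)c1ccc(OC(=O)C(C)(C)C)c(OC(=O)C(C)(C)C)c1 | intermediate
6 | 3-(benzyloxy)phenol | Oc1cccc(OCc2ccccc2)c1 | starting material
7 | (S)-3-(benzyloxy)phenyl 1-[3,4-bis(pivaloyloxy)phenyl]prop-2-yn-1-yl ether | c1(OCc2ccccc2)cccc(c1)O[C@H](c1ccc(OC(=O)C(C)(C)C)c(OC(=O)C(C)(C)C)c1)C#C | intermediate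
8 | (S)-7-(benzyloxy)-2-[3,4-bis(pivaloyloxy)phenyl]-2H-chromene | c1(OCc2ccccc2)ccc2c(c1)O[C@H](c1ccc(OC(=O)C(C)(C)C)c(OC(=O)C(C)(C)C)c1)C=C2 | intermediate
9 | (S)-2-[3,4-bis(pivaloyloxy)phenyl]chroman-7-ol | Oc1ccc2c(c1)O[C@H](c1ccc(OC(=O)C(C)(C)C)c(OC(=O)C(C)(C)C)c1)CC2 | intermediate
10 | prenyl bromide (1-bromo-3-methylbut-2-ene) | CC(C)=CCBr | starting material
11 | (S)-7-(3-methylbut-2-enyloxy)-2-[3,4-bis(pivaloyloxy)phenyl]chroman | CC(C)=CCOc1ccc2c(c1)O[C@H](c1ccc(OC(=O)C(C)(C)C)c(OC(=O)C(C)(C)C)c1)CC2 | intermediate
12 | (S)-4-[7-(3-methylbut-2-enyloxy)chroman-2-yl]benzene-1,2-diol | CC(C)=CCOc1ccc2c(c1)O[C@H](c1ccc(O)c(O)c1)CC2 | intermediate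
13 | 3-chloro-3-methylbut-1-yne | C#CC(C)(C)Cl | starting material
14 | (S)-2-[3,4-bis(2-methylbut-3-yn-2-yloxy)phenyl]-7-(3-methylbut-2-enyloxy)chroman | CC(C)=CCOc1ccc2c(c1)O[C@H](c1ccc(OC(C)(C)C#C)c(OC(C)(C)C#C)c1)CC2 | intermediate
15 | (S)-2-[3,4-bis(2-methylbut-3-en-2-yloxy)phenyl]-7-(3-methylbut-2-enyloxy)chroman | CC(C)=CCOc1ccc2c(c1)O[C@H](c1ccc(OC(C)(C)C=C)c(OC(C)(C)C=C)c1)CC2 | intermediate
16 | (S)-7-acetoxy-6-(2-methylbut-3-en-2-yl)-2-[3,4-diacetoxy-2,5-bis(3-methylbut-2-enyl)phenyl]chroman | C=CC(C)(C)c1cc2c(cc1OC(C)=O)O[C@H](c1cc(CC=C(C)C)c(OC(C)=O)c(OC(C)=O)c1CC=C(C)C)CC2 | intermediate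
17 | 4-[(2S)-7-hydroxy-6-(2-methylbut-3-en-2-yl)chroman-2-yl]-3,6-bis(3-methylbut-2-enyl)benzene-1,2-diol | C=CC(C)(C)c1cc2c(cc1O)O[C@H](c1cc(CC=C(C)C)c(O)c(O)c1CC=C(C)C)CC2 | target

## Step count and weak points

Total: 11 steps. Longest linear sequence: 11 steps, from 1 to 17; compounds 3, 6, 10 and 13 are used as purchased.

**Step 4 (key step).** The most likely failure is incomplete regiocontrol: some closure onto the ring carbon between the two oxygens, giving the 5-benzyloxy isomer. The benzyl group shields that carbon only modestly against a small terminal alkyne carbon. A lesser risk is partial ionisation of the O1–C2 bond by the Lewis acid, which would erode the enantiomeric purity. The fallback changes the substrate, not the catalyst. Acetate 5 is coupled under the step 3 conditions with 3-(triisopropylsilyloxy)phenol F1, a known phenol made by monosilylation of benzene-1,3-diol, to give the silyl analogue F2 of the propargyl ether. The isopropyl groups block both carbons next to the silyloxy group, so gold closure of F2 should give only the 7-silyloxy chromene F3. Hydrogenation over Pd/C gives the flavan F4, and Bu4NF buffered with AcOH returns to 9. This costs one more step than the benzyl route.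

**Step 3.** Two processes may interfere. The electron-rich ring of 6 may attack the allenylidene through carbon instead of oxygen, and facial selectivity may be insufficient with the electron-poor aryl group. The fallback sets out from aldehyde 2. Me2Zn-mediated addition of trimethylsilylacetylene with a ProPhenol ligand gives the silylated propargylic alcohol F5; its descriptor is S because the silylalkynyl arm outranks the aryl group. A Mitsunobu reaction with 6 inverts the carbinol to the silylated ether F6 (R by the same ranking, and the same spatial arrangement as 7). Bu4NF buffered with AcOH removes the silyl group and returns to 7.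

**Step 5.** Hydrogenolysis of the allylic, benzylic O1–C2 bond may compete with saturation of the alkene and open the ring to a 1,3-diarylpropane. The fallback reduces the alkene of 8 without a metal surface, by diimide generated from 2-nitrobenzenesulfonyl hydrazide and Et3N, to give the benzyl ether F7. In F7 the O1–C2 bond is only benzylic, and debenzylation with H2 over Pd/C then returns to 9.

**Step 8.** The second etherification has to place a tertiary ether next to the first and may stall at the mono-ether. The copper salt may also oxidise the catecholate, and a long-lived 4'-phenoxide could open the pyran ring. The fallback leaves copper acetylide chemistry: 12 is treated with tert-butyl 2-methylbut-3-en-2-yl carbonate and Pd(PPh3)4 in THF at 0 °C. The phenols attack the more substituted end of the π-allyl complex of the zerovalent palladium catalyst without added base, and 15 is formed directly, so step 9 is skipped. The temperature must stay low so that the catalyst does not ionise the prenyl ether on ring A.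

**Step 10.** Two processes are of concern: migration of the prenyl group to C8 instead of C6, and loss of the tertiary allyl groups by elimination at the temperature ring A requires. The fallback changes the order of events so that the two rearrangements are run separately.
- Bis-pivalate 11 is heated first with Ac2O in PhNEt2 at 195 °C to give the 7-acetoxy-6-(1,1-dimethylallyl) compound F8. A C8 isomer can be removed at this robust stage.
- iBu2AlH cleaves all three esters to the triol F9.
- Chloride 13 (2.2 equiv) with DBU and CuCl2·2H2O etherifies the catechol to F10. The phenol at C7, crowded by the neighbouring quaternary carbon, is expected to stay free.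
- Semi-hydrogenation over lead-poisoned Pd/CaCO3 gives F11.
- Ac2O in PhNEt2 at 125 °C effects the double Claisen rearrangement on ring B and acetylates all three phenols, which returns to 16.

## Further compounds

F1 | step 4 | 3-(triisopropylsilyloxy)phenol | CC(C)[Si](Oc1cccc(O)c1)(C(C)C)C(C)C
F2 | step 4 | (S)-1-[3,4-bis(pivaloyloxy)phenyl]prop-2-yn-1-yl 3-(triisopropylsilyloxy)phenyl ether | CC(C)[Si](C(C)C)(C(C)C)Oc1cccc(c1)O[C@H](c1ccc(OC(=O)C(C)(C)C)c(OC(=O)C(C)(C)C)c1)C#C
F3 | step 4 | (S)-2-[3,4-bis(pivaloyloxy)phenyl]-7-(triisopropylsilyloxy)-2H-chromene | CC(C)[Si](C(C)C)(C(C)C)Oc1ccc2c(c1)O[C@H](c1ccc(OC(=O)C(C)(C)C)c(OC(=O)C(C)(C)C)c1)C=C2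
F4 | step 4 | (S)-2-[3,4-bis(pivaloyloxy)phenyl]-7-(triisopropylsilyloxy)chroman | CC(C)[Si](C(C)C)(C(C)C)Oc1ccc2c(c1)O[C@H](c1ccc(OC(=O)C(C)(C)C)c(OC(=O)C(C)(C)C)c1)CC2
F5 | step 3 | (S)-1-[3,4-bis(pivaloyloxy)phenyl]-3-(trimethylsilyl)prop-2-yn-1-ol | O[C@@H](c1ccc(OC(=O)C(C)(C)C)c(OC(=O)C(C)(C)C)c1)C#C[Si](C)(C)C
F6 | step 3 | (R)-3-(benzyloxy)phenyl 1-[3,4-bis(pivaloyloxy)phenyl]-3-(trimethylsilyl)prop-2-yn-1-yl ether | c1(OCc2ccccc2)cccc(c1)O[C@H](c1ccc(OC(=O)C(C)(C)C)c(OC(=O)C(C)(C)C)c1)C#C[Si](C)(C)C
F7 | step 5 | (S)-7-(benzyloxy)-2-[3,4-bis(pivaloyloxy)phenyl]chroman | c1(OCc2ccccc2)ccc2c(c1)O[C@H](c1ccc(OC(=O)C(C)(C)C)c(OC(=O)C(C)(C)C)c1)CC2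
F0 | step 8 | none | none
F8 | step 10 | (S)-7-acetoxy-6-(2-methylbut-3-en-2-yl)-2-[3,4-bis(pivaloyloxy)phenyl]chroman | C=CC(C)(C)c1cc2c(cc1OC(C)=O)O[C@H](c1ccc(OC(=O)C(C)(C)C)c(OC(=O)C(C)(C)C)c1)CC2
F9 | step 10 | (S)-4-[7-hydroxy-6-(2-methylbut-3-en-2-yl)chroman-2-yl]benzene-1,2-diol | C=CC(C)(C)c1cc2c(cc1O)O[C@H](c1ccc(O)c(O)c1)CC2
F10 | step 10 | (S)-2-[3,4-bis(2-methylbut-3-yn-2-yloxy)phenyl]-6-(2-methylbut-3-en-2-yl)chroman-7-ol | C=CC(C)(C)c1cc2c(cc1O)O[C@H](c1ccc(OC(C)(C)C#C)c(OC(C)(C)C#C)c1)CC2
F11 | step 10 | (S)-2-[3,4-bis(2-methylbut-3-en-2-yloxy)phenyl]-6-(2-methylbut-3-en-2-yl)chroman-7-ol | C=CC(C)(C)c1cc2c(cc1O)O[C@H](c1ccc(OC(C)(C)C=C)c(OC(C)(C)C=C)c1)CC2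
A1 | alternative 1 | (S)-1-[3,4-bis(methoxymethoxy)-2,5-bis(3-methylbut-2-enyl)phenyl]-3-[2-bromo-4-(methoxymethoxy)-5-(2-methylbut-3-en-2-yl)phenyl]propan-1-ol | O[C@H](c1cc(CC=C(C)C)c(OCOC)c(OCOC)c1CC=C(C)C)CCc1cc(C(C)(C)C=C)c(OCOC)cc1Br
A2 | alternative 1 | tris(methoxymethyl) ether of the target | C=CC(C)(C)c1cc2c(cc1OCOC)O[C@H](c1cc(CC=C(C)C)c(OCOC)c(OCOC)c1CC=C(C)C)CC2
A3 | alternative 2 | caffeyl alcohol, (E)-4-(3-hydroxyprop-1-enyl)benzene-1,2-diol | OC/C=C/c1ccc(O)c(O)c1
A4 | alternative 2 | 3-(3-methylbut-2-enyloxy)phenol | CC(C)=CCOc1cccc(O)c1
A5 | alternative 2 | (E)-4-{3-[2-hydroxy-4-(3-methylbut-2-enyloxy)phenyl]prop-1-enyl}benzene-1,2-diol | CC(C)=CCOc1ccc(C/C=C/c2ccc(O)c(O)c2)c(O)c1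
A6 | alternative 2 | (S)-4-[7-(3-methylbut-2-enyloxy)chroman-2-yl]benzene-1,2-diol | CC(C)=CCOc1ccc2c(c1)O[C@H](c1ccc(O)c(O)c1)CC2
A7 | alternative 3 | (S)-4-(benzyloxy)-2-{1-[3,4-bis(methoxymethoxy)phenyl]prop-2-enyloxy}-1-vinylbenzene | C=Cc1ccc(OCc2ccccc2)cc1O[C@H](c1ccc(OCOC)c(OCOC)c1)C=C
A8 | alternative 3 | (S)-7-(benzyloxy)-2-[3,4-bis(methoxymethoxy)phenyl]-2H-chromene | c1(OCc2ccccc2)ccc2c(c1)O[C@H](c1ccc(OCOC)c(OCOC)c1)C=C2
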